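**Plan**

Atoms are numbered along the C22 acid chain (C1 = carboxyl carbon); the peroxide bridges C3 and C6 in a 1,2-dioxane.
- Retrosynthesis: cut the ester; then the ring O–C3 bond together with the C6 ketal configuration; then the C6 peroxyketal back to a ketone; then C2=C3 (Wittig), C5–C6 (Weinreb amide + Grignard) and C11–C12 (Sonogashira).
- Enabling feature: ring carbon C3 is beta to C1 (O–C3–C2–C1=O), so the O–C3 bond is the bond made when the C6 hydroperoxide adds to a C2=C3 enoate. C6 carries two oxygens (ring O and OMe), so it is an exchangeable, anomerically biased centre.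
- Forward: the chain is joined linearly (C6–C11 alkyne amide, then C12–C22 iodoalkene, then C3–C5, then C1–C2). The only ring is closed in the penultimate step from a racemic acyclic hydroperoxy ketal.
- Stereochemistry: C3 (S) comes from a chiral amine–squaramide catalyst that acts on both enantiomers of the precursor. C6 (R) comes from acid-mediated anomeric equilibration in the same flask, which funnels both ketal epimers into the cis isomer. Both E alkenes come from hydrozirconation and a stabilised ylide.

Key step: step 7

Assumption: the quinine-derived squaramide is taken as the pseudoenantiomer that delivers the peroxide to the Si face of C3. If the quinidine-derived one, 3-[[3,5-bis(trifluoromethyl)phenyl]amino]-4-[[(9R)-6'-methoxycinchonan-9-yl]amino]cyclobut-3-ene-1,2-dione, proves to be the one that does so, it replaces it without other change.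

**Route**

Step 1
Reactants: 1 undec-1-yne
Product: 3 (E)-1-iodoundec-1-ene, via alkenylzirconocene chloride 2 (not isolated)
Conditions: Cp2Zr(H)Cl (1.2 equiv), THF, rt; then I2, 0 °C
Reagents that add atoms: iodine, II
Why: Syn-hydrozirconation places zirconium on the terminal carbon and iodinolysis of the C–Zr bond goes with retention, so the E-alkenyl iodide should form as one isomer (hydrozirconation–iodination).

Step 2
Reactants: 4 hex-5-ynoic acid; 5 N,O-dimethylhydroxylamine hydrochloride
Product: 7 N-methoxy-N-methylhex-5-ynamide, via acyl imidazole 6 (not isolated)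
Conditions: 1,1'-carbonyldiimidazole (1.1 equiv), CH2Cl2, rt; then 5, rt
Reagents that add atoms: none
Why: Activation of the acid as the acyl imidazole followed by aminolysis is a standard Weinreb amide synthesis and leaves the terminal alkyne untouched.

Step 3
Reactants: 7 N-methoxy-N-methylhex-5-ynamide; 3 (E)-1-iodoundec-1-ene
Product: 8 (E)-N-methoxy-N-methylheptadec-7-en-5-ynamide
Conditions: PdCl2(PPh3)2 (2 mol %), CuI (4 mol %), Et3N, THF, rt
Reagents that add atoms: none
Why: Sonogashira coupling of a terminal alkyne with an E-alkenyl iodide keeps the alkene geometry and tolerates the Weinreb amide.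

Step 4
Reactants: 8 (E)-N-methoxy-N-methylheptadec-7-en-5-ynamide; 9 [2-(1,3-dioxolan-2-yl)ethyl]magnesium bromide
Product: 12 (E)-4-oxoicos-10-en-8-ynal, via magnesium tetrahedral adduct 10 (not isolated), via ketone acetal 11 (not isolated)
Conditions: THF, 0 °C to rt; then 2 M aq. HCl, THF, rt
Reagents that add atoms: water, O
Why: The Weinreb amide stops at the chelated tetrahedral adduct so that the Grignard reagent adds only once (Weinreb ketone synthesis), and the acidic aqueous quench releases the ketone and hydrolyses the dioxolane to the aldehyde.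

Step 5
Reactants: 12 (E)-4-oxoicos-10-en-8-ynal; 13 methyl (triphenylphosphoranylidene)acetate
Product: 14 methyl (2E,12E)-6-oxodocosa-2,12-dien-10-ynoate
Conditions: CH2Cl2, rt
Reagents that add atoms: none
Why: The stabilised ylide reacts with the aldehyde and not with the ketone and should give the E-enoate (Wittig reaction).

Step 6
Reactants: 14 methyl (2E,12E)-6-oxodocosa-2,12-dien-10-ynoate
Product: 15 methyl (2E,12E)-6-hydroperoxy-6-methoxydocosa-2,12-dien-10-ynoate (racemic at C6)
Conditions: urea–hydrogen peroxide, Sc(OTf)3 (10 mol %), MeOH, rt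
Reagents that add atoms: hydrogen peroxide (as its urea adduct), OO; methanol, CO
Why: Sc(OTf)3 in methanol converts the ketone into a methyl oxocarbenium ion that hydrogen peroxide traps, a known acid-catalysed peroxyketalisation of keto enoates; enoate and enyne are inert to these non-basic conditions and the new centre is left racemic on purpose.

Step 7
Reactants: 15 methyl (2E,12E)-6-hydroperoxy-6-methoxydocosa-2,12-dien-10-ynoate
Product: 17 methyl 2-[(3S,6R)-6-[(E)-hexadec-6-en-4-yn-1-yl]-6-methoxy-1,2-dioxan-3-yl]acetate, via ketal-epimer mixture 16 (not isolated)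
Conditions: 3-[[3,5-bis(trifluoromethyl)phenyl]amino]-4-[[(8α,9S)-6'-methoxycinchonan-9-yl]amino]cyclobut-3-ene-1,2-dione (10 mol %), toluene, −20 to 0 °C; then MeOH (10 equiv), (+)-camphor-10-sulfonic acid (30 mol %), CH2Cl2, 0 °C to rt
Reagents that add atoms: methanol, CO
Why: Proposed new method: the quinuclidine nitrogen of the catalyst takes the proton of the hydroperoxy group (an alpha-effect nucleophile whose acidity matches that of the ammonium ion) while the squaramide N–H pair binds the ester carbonyl, and the ion-paired peroxide adds to C3 of the enoate, after which the ester enol is protonated at C2. The closest known reaction types are the achiral amine-mediated cyclisation of hydroperoxy ketals onto enoates that gives 3-methoxy-1,2-dioxanes and the enantioselective intramolecular oxa-Michael addition of alcohols under bifunctional amine–hydrogen-bond-donor catalysis; what is new is the hydroperoxide nucleophile in the chiral version. The single ring, the 1,2-dioxane, closes in the 6-exo-trig mode through a chair-like transition state. The new centre C3 is controlled by the catalyst, which has to deliver the peroxide to the Si face of C3 in both enantiomers of 15, so that the (3S,6R) and (3S,6S) esters 16 form; the remote ketal centre is expected to exert little influence because the achiral version is known to be weakly diastereoselective. C6 is then controlled by thermodynamics: the acid ionises the C6–OMe bond to a ring peroxycarbenium ion (or opens and recloses the ring O–C6 bond through the methyl oxocarbenium ion), and the equilibrium should settle on the chair with axial methoxy (anomeric effect) and both carbon substituents equatorial, which is the cis (3S,6R) ester. The step needs enantioface selectivity over a background reaction, retention of the peroxide over epoxide closure of the enolate onto the O–O bond, and no retro-Michael opening; the weakly basic catalyst with its protic ammonium partner, the low temperature in a non-polar solvent, and the acid quench that stops all base-mediated pathways before C6 equilibrates should secure these.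

Step 8
Reactants: 17 methyl 2-[(3S,6R)-6-[(E)-hexadec-6-en-4-yn-1-yl]-6-methoxy-1,2-dioxan-3-yl]acetate
Product: 19 2-[(3S,6R)-6-[(E)-hexadec-6-en-4-yn-1-yl]-6-methoxy-1,2-dioxan-3-yl]acetic acid (target), via lithium carboxylate 18 (not isolated)
Conditions: LiOH (2 equiv), THF/H2O, 0 °C; then dilute aq. HCl to pH 4, 0 °C
Reagents that add atoms: lithium hydroxide, [Li+].[OH-]
Why: Hydroxide attacks the ester carbonyl faster than it removes the alpha proton and the peroxyketal is stable to base, so saponification at 0 °C should free the acid without ring opening; neither stereocentre is touched.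

**Compound list**

1 | undec-1-yne | CCCCCCCCCC#C | starting material
2 | chlorobis(cyclopentadienyl)[(E)-undec-1-en-1-yl]zirconium | CCCCCCCCC/C=C/[Zr](Cl)(C1C=CC=C1)C1C=CC=C1 | intermediate (not isolated)
3 | (E)-1-iodoundec-1-ene | CCCCCCCCC/C=C/I | intermediate
4 | hex-5-ynoic acid | C#CCCCC(=O)O | starting material
5 | N,O-dimethylhydroxylamine hydrochloride | CNOC.Cl | starting material
6 | 1-(hex-5-ynoyl)-1H-imidazole | C#CCCCC(=O)n1ccnc1 | intermediate (not isolated)
7 | N-methoxy-N-methylhex-5-ynamide | C#CCCCC(=O)N(C)OC | intermediate
8 | (E)-N-methoxy-N-methylheptadec-7-en-5-ynamide | CCCCCCCCC/C=C/C#CCCCC(=O)N(C)OC | intermediate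
9 | [2-(1,3-dioxolan-2-yl)ethyl]magnesium bromide | Br[Mg]CCC1OCCO1 | starting material
10 | bromomagnesium (E)-1-(1,3-dioxolan-2-yl)-3-[methoxy(methyl)amino]nonadec-9-en-7-yn-3-olate | CCCCCCCCC/C=C/C#CCCCC(O[Mg]Br)(N(C)OC)CCC1OCCO1 | intermediate (not isolated)
11 | (E)-1-(1,3-dioxolan-2-yl)nonadec-9-en-7-yn-3-one | CCCCCCCCC/C=C/C#CCCCC(=O)CCC1OCCO1 | intermediate (not isolated)
12 | (E)-4-oxoicos-10-en-8-ynal | CCCCCCCCC/C=C/C#CCCCC(=O)CCC=O | intermediate
13 | methyl (triphenylphosphoranylidene)acetate | COC(=O)C=P(c1ccccc1)(c1ccccc1)c1ccccc1 | starting material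
14 | methyl (2E,12E)-6-oxodocosa-2,12-dien-10-ynoate | CCCCCCCCC/C=C/C#CCCCC(=O)CC/C=C/C(=O)OC | intermediate
15 | methyl (2E,12E)-6-hydroperoxy-6-methoxydocosa-2,12-dien-10-ynoate, racemic at C6 | CCCCCCCCC/C=C/C#CCCCC(OC)(OO)CC/C=C/C(=O)OC | intermediate
16 | methyl 2-[(3S)-6-[(E)-hexadec-6-en-4-yn-1-yl]-6-methoxy-1,2-dioxan-3-yl]acetate, both epimers at the ketal carbon | CCCCCCCCC/C=C/C#CCCCC1(OC)CC[C@@H](CC(=O)OC)OO1 | intermediate (not isolated)
17 | methyl 2-[(3S,6R)-6-[(E)-hexadec-6-en-4-yn-1-yl]-6-methoxy-1,2-dioxan-3-yl]acetate | CCCCCCCCC/C=C/C#CCCC[C@]1(OC)CC[C@@H](CC(=O)OC)OO1 | intermediate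
18 | lithium 2-[(3S,6R)-6-[(E)-hexadec-6-en-4-yn-1-yl]-6-methoxy-1,2-dioxan-3-yl]acetate | CCCCCCCCC/C=C/C#CCCC[C@]1(OC)CC[C@@H](CC(=O)[O-])OO1.[Li+] | intermediate (not isolated)
19 | 2-[(3S,6R)-6-[(E)-hexadec-6-en-4-yn-1-yl]-6-methoxy-1,2-dioxan-3-yl]acetic acid | CCCCCCCCC/C=C/C#CCCC[C@]1(OC)CC[C@@H](CC(=O)O)OO1 | target

**Count and risks**

Total step count: 8. Longest linear sequence: 7 steps (steps 2 to 8, from hex-5-ynoic acid).

Steps most likely to fail:

1. Step 7. The catalyst may give poor enantioface control, or the addition to the alkyl enoate may be so slow that an unselective background closure takes over; the anomeric equilibration may also stop short of a clean cis preference. Fallback: from 15, the established achiral closure with Et2NH in CF3CH2OH gives the dioxane ester as the mixture of all four stereoisomers F1. The acid/methanol equilibration of step 7 turns this into the racemic cis ester F2. Preparative chromatography on a chiral stationary phase (cellulose tris(3,5-dimethylphenylcarbamate)) then delivers 17, where the route is rejoined.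

2. Step 6. The acid-mediated exchange may stall at a mixture of ketone, dimethyl ketal and hydroperoxy ketal, or run on to the geminal bis-hydroperoxide. Fallback: from 14, ketalisation with HC(OMe)3 and pyridinium p-toluenesulfonate in MeOH gives the isolated dimethyl ketal methyl (2E,12E)-6,6-dimethoxydocosa-2,12-dien-10-ynoate F3. Exchange of one methoxy group with anhydrous ethereal H2O2 and catalytic camphorsulfonic acid at 0 °C (transperoxyketalisation) then gives 15, where the route is rejoined.

3. Step 4. The 1,4-keto aldehyde may cyclodehydrate or self-condense during the prolonged acidic unmasking in the same flask. Fallback: from 8, addition of the Grignard reagent [3-[(tert-butyldimethylsilyl)oxy]propyl]magnesium bromide F4 (from the commercial bromide and Mg) gives, through the magnesium tetrahedral adduct F5 and aqueous NH4Cl work-up, the ketone silyl ether (E)-1-[(tert-butyldimethylsilyl)oxy]icos-10-en-8-yn-4-one F6. HF·pyridine in THF removes the silyl group to give the hydroxy ketone (E)-1-hydroxyicos-10-en-8-yn-4-one F7. Oxidation with Dess–Martin periodinane buffered with NaHCO3 in the presence of ylide 13 forms 12 only transiently under neutral conditions and traps it at once, so the route is rejoined at 14.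

**Further compounds**

F1 | step 7 | methyl 2-[6-[(E)-hexadec-6-en-4-yn-1-yl]-6-methoxy-1,2-dioxan-3-yl]acetate, all four stereoisomers | CCCCCCCCC/C=C/C#CCCCC1(OC)CCC(CC(=O)OC)OO1
F2 | step 7 | racemic cis ester, methyl 2-[(3S,6R)- and (3R,6S)-6-[(E)-hexadec-6-en-4-yn-1-yl]-6-methoxy-1,2-dioxan-3-yl]acetate | CCCCCCCCC/C=C/C#CCCC[C@]1(OC)CC[C@@H](CC(=O)OC)OO1.CCCCCCCCC/C=C/C#CCCC[C@@]1(OC)CC[C@H](CC(=O)OC)OO1
F3 | step 6 | methyl (2E,12E)-6,6-dimethoxydocosa-2,12-dien-10-ynoate | CCCCCCCCC/C=C/C#CCCCC(OC)(OC)CC/C=C/C(=O)OC
F4 | step 4 | [3-[(tert-butyldimethylsilyl)oxy]propyl]magnesium bromide | Br[Mg]CCCO[Si](C)(C)C(C)(C)C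
F5 | step 4 | bromomagnesium (E)-1-[(tert-butyldimethylsilyl)oxy]-4-[methoxy(methyl)amino]icos-10-en-8-yn-4-olate | CCCCCCCCC/C=C/C#CCCCC(O[Mg]Br)(N(C)OC)CCCO[Si](C)(C)C(C)(C)C
F6 | step 4 | (E)-1-[(tert-butyldimethylsilyl)oxy]icos-10-en-8-yn-4-one | CCCCCCCCC/C=C/C#CCCCC(=O)CCCO[Si](C)(C)C(C)(C)C
F7 | step 4 | (E)-1-hydroxyicos-10-en-8-yn-4-one | CCCCCCCCC/C=C/C#CCCCC(=O)CCCO
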